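I draw a straight line. That is the bench habit for a slow flask: replace the curve by its mean rate and carry that rate to the asked time.

the same everywhere: starting material 40 mM; added ligand 0.24 mM
- maple: partner 32 mM; protic impurity 18 mM; free catalyst 80 µM; run made earlier
- larch: partner 64 mM; protic impurity 12 mM; free catalyst 80 µM; run made earlier
- Wednesday's: partner 32.0 mM; protic impurity 12.0 mM; free catalyst 80 µM; time 1.0 h
- Saturday's: partner 32.0 mM; protic impurity 12.0 mM; free catalyst 120 µM; time 0.25 h

| run | time / min | product / % |
|---|---|---|
| maple | 1.50 | 0.2 |
| maple | 3.00 | 1.3 |
| maple | 5.00 | 1.4 |
| maple | 6.00 | 1.4 |
| maple | 8.00 | 2.8 |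
| maple | 10.0 | 3.3 |
| maple | 12.0 | 2.5 |
| larch | 0.667 | 0 |
| larch | 2.00 | 1.0 |
| larch | 3.00 | 0.7 |
| larch | 5.00 | 2.1 |
| larch | 8.00 | 3.3 |
| larch | 10.0 | 4.3 |
| larch | 12.0 | 4.8 |

(standard deviation of a reading: 0.5 percentage points)

1. the flask that ends with the higher amount of product, in percent of the starting material charged, or "neither" when 2 percentage points or less lies between them (Wednesday's / Saturday's / neither)
2. final product, as a percentage of the starting material charged, in Wednesday's
3. final product, as a percentage of the starting material charged, in Saturday's

- no earlier run changes the charge of free catalyst; that part of a forecast is a guess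

The maple run and the larch run each stand one charge away from Wednesday's flask: the maple run in its protic impurity, 18 mM against 12.0 mM, and the larch run in its partner, 64 mM against 32.0 mM. I take the maple run, whose partner charge equals that of Wednesday's flask, and this is my choice, not a finding, since the larch run stands just as near. Dividing the sum of the last 3 maple readings by the sum of their times smooths the scatter, and carried to 1.0 h this mean rate gives 17.2 % for Wednesday's flask. Scaled by the catalyst ratio, which is a guess, and by the shorter time, it gives 6.45 % for Saturday's flask. Wednesday's flask therefore ends higher by 11 percentage points, which is more than the margin of 2 points.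

A line has a border, and the charges give it. The partner is the limiting reagent, 32.0 mM against 40 mM of starting material. I assume, though these readings cannot show it, that each protic impurity takes one partner and each product needs one. That gives a ceiling of 50.0 %, the partner left after the impurity's share, over the starting material charged. Wednesday's line meets it at 2.91 h, and the asked 1.0 h is a third of that, so I let the mean rate stand.

The forecast names Wednesday's, with 20 % for Wednesday's flask and 8.5 % for Saturday's flask, both higher than my figures. Of its Wednesday's figure it says “I shade this down for consumption and possible catalyst decay”.

    catalyst intermediate B → by-product + catalyst intermediate C (k = 0.0360 /s)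
    starting material + free catalyst ⇌ catalyst intermediate A (K = 14.0 /M, k = 53.0 /M/s)
    partner + catalyst intermediate A → catalyst intermediate B (k = 17.0 /M/s)
    catalyst intermediate C → free catalyst + product (k = 2.60 /s)
    free catalyst + added ligand ⇌ idle complex (K = 1500 /M, k = 14.0 /M/s)
    partner + protic impurity → quenched reagent (k = 0.0710 /M/s)

Wednesday's flask gives 17.5 % and Saturday's flask 7.20 %, so Wednesday's ends higher. At 1.00 h, Wednesday's flask holds 0.945 % of its protic impurity and 11.9 mM of quenched reagent. Left to 10.0 h, Wednesday's flask stands at 50.0 %, level with the ceiling of 50.0 %, with 0.0396 % of its partner remaining. Saturday's flask at 2.50 h has 44.4 %, and the partner still there, 6.97 % of its charge, is worth 5.58 % of the starting material charged.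

The earlier runs and the new flask stem from a simulated flask from invented constants.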